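**Plan**

Numbering follows the benzofuranone core of the target (O1, C2=O, C3, C3a, C4–C7, C7a); C2′ is the side-chain stereocentre.
Retrosynthesis: cut the C4–O ester bond with allylic transposition back to a C6 tertiary carbinol, then the C3=CH2 bond, the C6–CH3 bond and the C4=C5 unsaturation (back to a C6 ketone), then the lactone O1–C7a bond, then the carbocycle (back to an anisole) and the aryl–C2′ bond.
Forward: the side chain is joined to 3-bromo-4-methoxyphenylacetic acid; Birch reduction gives the six-membered carbocycle; the γ-lactone ring is closed onto it; the C6 ketone is then spent on the C6 methyl group, the C5=C6 alkene and the C4 acyloxy group.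
Enabling feature: C7a lies β to C6 (the former anisole carbon), and C3a, para to C6, carries the CH2CO2H arm, so in the derived cyclohex-2-enone C7a is a Michael terminus placed 5-exo to the carboxyl group.
Stereochemistry: C2′ from asymmetric hydrogenation; C3a from catalyst-controlled γ-protonation; C7a from the enforced cis ring fusion; C4 from capture of an allyl cation on the convex face.

Key step: step 5

Assumption: compounds 1, 3 and 16 are taken as commercial; TBS = tert-butyldimethylsilyl.

**Route**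

Step 1
Reactants: 1 tert-butyldimethyl(pent-4-yn-1-yloxy)silane
Product: 2 2-[5-(TBSO)pent-1-en-2-yl]-4,4,5,5-tetramethyl-1,3,2-dioxaborolane
Conditions: iBu2AlH (1.3 equiv), Ni(dppp)Cl2 (3 mol %), THF, 0 °C to rt; then MeOBpin, 0 to 80 °C
Reagents that add atoms: 2-methoxy-4,4,5,5-tetramethyl-1,3,2-dioxaborolane, COB1OC(C)(C)C(C)(C)O1
Why: Hydroalumination of a terminal alkyne under Ni(dppp)Cl2 catalysis is α-selective and the internal alkenylalane exchanges with the methoxyborate, so the 1,1-disubstituted alkenylboronate should form (hydrometalation then transmetalation).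

Step 2
Reactants: 2 2-[5-(TBSO)pent-1-en-2-yl]-4,4,5,5-tetramethyl-1,3,2-dioxaborolane, 3 2-(3-bromo-4-methoxyphenyl)acetic acid
Product: 4 2-{3-[5-(TBSO)pent-1-en-2-yl]-4-methoxyphenyl}acetic acid
Conditions: Pd(dppf)Cl2 (3 mol %), K2CO3, 1,4-dioxane/H2O, 80 °C; then citric acid (aq) to pH 4
Reagents that add atoms: none
Why: Suzuki–Miyaura coupling of an aryl bromide with an alkenylboronate, in which the carboxylate and the silyl ether tolerate aqueous carbonate and no stereocentre is involved.

Step 3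
Reactants: 4 2-{3-[5-(TBSO)pent-1-en-2-yl]-4-methoxyphenyl}acetic acid
Product: 5 2-{3-[(2S)-5-(TBSO)pentan-2-yl]-4-methoxyphenyl}acetic acid
Conditions: H2 (50 bar), [Ir(cod)(L)][B(C6H3(CF3)2)4] (1 mol %; L = chiral phosphinooxazoline), CH2Cl2, rt
Reagents that add atoms: none
Why: Asymmetric hydrogenation of an unfunctionalised 2-aryl-1-alkene with the cationic complex [Ir(cod)(L)]+, which distinguishes the enantiotopic faces through the aryl versus alkyl substituent; the ligand antipode that delivers the (2S) centre is used.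

Step 4
Reactants: 5 2-{3-[(2S)-5-(TBSO)pentan-2-yl]-4-methoxyphenyl}acetic acid
Product: 7 2-{4-oxo-5-[(2S)-5-(TBSO)pentan-2-yl]cyclohex-1-en-1-yl}acetic acid (C5 epimers), via dienol ether 6 (not isolated)
Conditions: Li, NH3 (l), THF, t-BuOH, −78 to −33 °C; NH4Cl; then (CO2H)2, THF/H2O, rt
Reagents that add atoms: water, O
Why: Birch reduction protonates the two unsubstituted positions para to each other (future C4 and C7) so that methoxy and both alkyl groups stay on sp2 carbons, and mild acid then hydrolyses only the enol ether, leaving the C3a=C7a alkene unconjugated; C5 forms as a mixture that is removed in step 6.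

Step 5
Reactants: 7 2-{4-oxo-5-[(2S)-5-(TBSO)pentan-2-yl]cyclohex-1-en-1-yl}acetic acid (C5 epimers)
Product: 9 (3aR,7aR)-5-[(2S)-5-(TBSO)pentan-2-yl]hexahydro-1-benzofuran-2,6-dione (C5 epimers), via conjugated enone acid 8 (not isolated)
Conditions: 9-amino-9-deoxy-epi-quinine (20 mol %; or its quinidine-derived pseudoenantiomer, whichever gives 3aR), toluene, −20 °C to rt
Reagents that add atoms: none
Why: Proposed new method: the primary amine of the catalyst condenses with the C6 ketone, its tertiary amine removes an α-hydrogen at C7 to give a dienamine, and the resulting ammonium protonates C3a (γ) enantioselectively to form the conjugated iminium of 8, after which the carboxylate on the C3a arm adds to C7a (β) and hydrolysis releases 9. The closest known reaction types are the amine-catalysed enantioselective isomerisation of Birch-derived 4-substituted cyclohex-3-enones to cyclohex-2-enones and the conjugate lactonisation of 4-(carboxymethyl)cyclohex-2-enones; running both on the free acid in one flask is the new element. One ring closes, the γ-lactone, by 5-exo-trig oxa-Michael addition that forms O1–C7a. C3a is set by the catalyst-controlled protonation, and C7a follows from C3a because the short CH2–CO2 tether can reach C7a only on the face it occupies, which enforces the cis ring fusion. The step needs γ- rather than α-protonation and no racemic background shift: the conjugated iminium is drained irreversibly by lactonisation, and the weakly acidic substrate is the only acid present. The epimerisable C5 centre is irrelevant because it becomes sp2 in step 6.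

Step 6
Reactants: 9 (3aR,7aR)-5-[(2S)-5-(TBSO)pentan-2-yl]hexahydro-1-benzofuran-2,6-dione (C5 epimers)
Product: 11 (3aS,7aR)-5-[(2S)-5-(TBSO)pentan-2-yl]-3,3a,7,7a-tetrahydro-1-benzofuran-2,6-dione, via trimethylsilyl enol ether 10 (not isolated)
Conditions: Me3SiCl, NaI, Et3N, MeCN, 0 °C to rt; then Pd(OAc)2 (1.1 equiv), MeCN, rt
Reagents that add atoms: chlorotrimethylsilane, C[Si](C)(C)Cl (its silyl group is carried by intermediate 10 only; no reagent atom remains in 11)
Why: Saegusa–Ito oxidation, in which equilibrating soft enolisation should favour the more substituted C5=C6 silyl enol ether (the C7 side is deactivated by the adjacent C7a–O bond) and syn β-hydride elimination toward the ring C4–H after transfer of the enolate to Pd(OAc)2 gives the endocyclic enone, both C5 epimers converging.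

Step 7
Reactants: 11 (3aS,7aR)-5-[(2S)-5-(TBSO)pentan-2-yl]-3,3a,7,7a-tetrahydro-1-benzofuran-2,6-dione
Product: 12 (3aS,7aR)-6-hydroxy-6-methyl-5-[(2S)-5-(TBSO)pentan-2-yl]-3a,6,7,7a-tetrahydro-1-benzofuran-2(3H)-one (C6 epimers)
Conditions: MeLi, CeCl3, THF, −78 °C
Reagents that add atoms: methyllithium, [Li]C
Why: 1,2-Addition of the weakly basic reagent MeCeCl2 to the enone carbonyl at −78 °C, which spares the lactone and avoids enolisation toward C7 (expulsion of the lactone carboxylate and aromatisation); the new C6 centre is lost again in step 9.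

Step 8
Reactants: 12 (3aS,7aR)-6-hydroxy-6-methyl-5-[(2S)-5-(TBSO)pentan-2-yl]-3a,6,7,7a-tetrahydro-1-benzofuran-2(3H)-one (C6 epimers)
Product: 15 (3aR,7aR)-6-hydroxy-6-methyl-3-methylidene-5-[(2S)-5-(TBSO)pentan-2-yl]-3a,6,7,7a-tetrahydro-1-benzofuran-2(3H)-one (C6 epimers), via Mannich base 13 (not isolated), via trimethylammonium iodide 14 (not isolated)
Conditions: LiN(iPr)2 (2.2 equiv), THF, −78 °C; CH2=NMe2 I, −78 to 0 °C; then MeI, MeOH, rt; then NaHCO3 (aq), CH2Cl2
Reagents that add atoms: N,N-dimethylmethyleneiminium iodide (Eschenmoser's salt), C=[N+](C)C.[I-]; iodomethane, CI (its methyl group is carried by intermediate 14 only)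
Why: Mannich reaction of the lactone enolate (formed beside the tertiary alkoxide) with Eschenmoser's salt, N-methylation and base-induced loss of trimethylamine give the exocyclic methylene (α-methylenation of a γ-lactone) without touching C3a or C7a.

Step 9
Reactants: 15 (3aR,7aR)-6-hydroxy-6-methyl-3-methylidene-5-[(2S)-5-(TBSO)pentan-2-yl]-3a,6,7,7a-tetrahydro-1-benzofuran-2(3H)-one (C6 epimers), 16 3-methylbutanoic acid
Product: 17 (3aR,4S,7aR)-5-[(2S)-5-(TBSO)pentan-2-yl]-6-methyl-3-methylidene-2-oxo-2,3,3a,4,7,7a-hexahydro-1-benzofuran-4-yl 3-methylbutanoate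
Conditions: (+)-camphor-10-sulfonic acid (10 mol %), 16 (10 equiv), CH2Cl2, −20 to 0 °C
Reagents that add atoms: none
Why: Acid-catalysed allylic transposition of a tertiary allylic alcohol, in which ionisation gives the C4–C5–C6 allyl cation and the carboxylic acid should capture it at the secondary terminus C4 on the convex face (anti to C3 of the cis-fused lactone), setting (4S) and the tetrasubstituted C5=C6 alkene.

Step 10
Reactants: 17 (3aR,4S,7aR)-5-[(2S)-5-(TBSO)pentan-2-yl]-6-methyl-3-methylidene-2-oxo-2,3,3a,4,7,7a-hexahydro-1-benzofuran-4-yl 3-methylbutanoate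
Product: 18 (3aR,4S,7aR)-5-[(2S)-5-hydroxypentan-2-yl]-6-methyl-3-methylidene-2-oxo-2,3,3a,4,7,7a-hexahydro-1-benzofuran-4-yl 3-methylbutanoate
Conditions: HF·pyridine, THF, 0 °C to rt
Reagents that add atoms: none
Why: Fluoride cleavage of the primary silyl ether under buffered acidic conditions that should leave the allylic ester, the lactone and the α-methylene group intact.

**Compound list**

1 | tert-butyldimethyl(pent-4-yn-1-yloxy)silane | C#CCCCO[Si](C)(C)C(C)(C)C | starting material
2 | 2-[5-(tert-butyldimethylsilyloxy)pent-1-en-2-yl]-4,4,5,5-tetramethyl-1,3,2-dioxaborolane | C=C(CCCO[Si](C)(C)C(C)(C)C)B1OC(C)(C)C(C)(C)O1 | intermediate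
3 | 2-(3-bromo-4-methoxyphenyl)acetic acid | COc1ccc(CC(=O)O)cc1Br | starting material
4 | 2-{3-[5-(tert-butyldimethylsilyloxy)pent-1-en-2-yl]-4-methoxyphenyl}acetic acid | COc1ccc(CC(=O)O)cc1C(=C)CCCO[Si](C)(C)C(C)(C)C | intermediate
5 | 2-{3-[(2S)-5-(tert-butyldimethylsilyloxy)pentan-2-yl]-4-methoxyphenyl}acetic acid | COc1ccc(CC(=O)O)cc1[C@@H](C)CCCO[Si](C)(C)C(C)(C)C | intermediate
6 | 2-{4-methoxy-5-[(2S)-5-(tert-butyldimethylsilyloxy)pentan-2-yl]cyclohexa-1,4-dien-1-yl}acetic acid | COC1=C([C@@H](C)CCCO[Si](C)(C)C(C)(C)C)CC(CC(=O)O)=CC1 | intermediate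
7 | 2-{4-oxo-5-[(2S)-5-(tert-butyldimethylsilyloxy)pentan-2-yl]cyclohex-1-en-1-yl}acetic acid (C5 epimers) | OC(=O)CC1=CCC(=O)C([C@@H](C)CCCO[Si](C)(C)C(C)(C)C)C1 | intermediate
8 | 2-{(1R)-4-oxo-5-[(2S)-5-(tert-butyldimethylsilyloxy)pentan-2-yl]cyclohex-2-en-1-yl}acetic acid (C5 epimers) | C1[C@H](CC(=O)O)C=CC(=O)C1[C@@H](C)CCCO[Si](C)(C)C(C)(C)C | intermediate
9 | (3aR,7aR)-5-[(2S)-5-(tert-butyldimethylsilyloxy)pentan-2-yl]hexahydro-1-benzofuran-2,6-dione (C5 epimers) | C1C(=O)O[C@@H]2CC(=O)C([C@@H](C)CCCO[Si](C)(C)C(C)(C)C)C[C@H]12 | intermediate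
10 | (3aR,7aR)-5-[(2S)-5-(tert-butyldimethylsilyloxy)pentan-2-yl]-6-(trimethylsilyloxy)-3a,4,7,7a-tetrahydro-1-benzofuran-2(3H)-one | C1C(=O)O[C@@H]2CC(O[Si](C)(C)C)=C([C@@H](C)CCCO[Si](C)(C)C(C)(C)C)C[C@H]12 | intermediate
11 | (3aS,7aR)-5-[(2S)-5-(tert-butyldimethylsilyloxy)pentan-2-yl]-3,3a,7,7a-tetrahydro-1-benzofuran-2,6-dione | C1C(=O)O[C@@H]2CC(=O)C([C@@H](C)CCCO[Si](C)(C)C(C)(C)C)=C[C@H]12 | intermediate
12 | (3aS,7aR)-6-hydroxy-6-methyl-5-[(2S)-5-(tert-butyldimethylsilyloxy)pentan-2-yl]-3a,6,7,7a-tetrahydro-1-benzofuran-2(3H)-one (C6 epimers) | C1C(=O)O[C@@H]2CC(C)(O)C([C@@H](C)CCCO[Si](C)(C)C(C)(C)C)=C[C@H]12 | intermediate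
13 | (3aR,7aR)-3-[(dimethylamino)methyl]-6-hydroxy-6-methyl-5-[(2S)-5-(tert-butyldimethylsilyloxy)pentan-2-yl]-3a,6,7,7a-tetrahydro-1-benzofuran-2(3H)-one (C3 and C6 epimers) | CN(C)CC1C(=O)O[C@@H]2CC(C)(O)C([C@@H](C)CCCO[Si](C)(C)C(C)(C)C)=C[C@H]12 | intermediate
14 | {(3aR,7aR)-6-hydroxy-6-methyl-2-oxo-5-[(2S)-5-(tert-butyldimethylsilyloxy)pentan-2-yl]-2,3,3a,6,7,7a-hexahydro-1-benzofuran-3-yl}-N,N,N-trimethylmethanaminium iodide | C[N+](C)(C)CC1C(=O)O[C@@H]2CC(C)(O)C([C@@H](C)CCCO[Si](C)(C)C(C)(C)C)=C[C@H]12.[I-] | intermediate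
15 | (3aR,7aR)-6-hydroxy-6-methyl-3-methylidene-5-[(2S)-5-(tert-butyldimethylsilyloxy)pentan-2-yl]-3a,6,7,7a-tetrahydro-1-benzofuran-2(3H)-one (C6 epimers) | C=C1C(=O)O[C@@H]2CC(C)(O)C([C@@H](C)CCCO[Si](C)(C)C(C)(C)C)=C[C@H]12 | intermediate
16 | 3-methylbutanoic acid | CC(C)CC(=O)O | starting material
17 | (3aR,4S,7aR)-5-[(2S)-5-(tert-butyldimethylsilyloxy)pentan-2-yl]-6-methyl-3-methylidene-2-oxo-2,3,3a,4,7,7a-hexahydro-1-benzofuran-4-yl 3-methylbutanoate | C=C1C(=O)O[C@@H]2CC(C)=C([C@@H](C)CCCO[Si](C)(C)C(C)(C)C)[C@@H](OC(=O)CC(C)C)[C@H]12 | intermediate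
18 | (3aR,4S,7aR)-5-[(2S)-5-hydroxypentan-2-yl]-6-methyl-3-methylidene-2-oxo-2,3,3a,4,7,7a-hexahydro-1-benzofuran-4-yl 3-methylbutanoate | C=C1C(=O)O[C@@H]2CC(C)=C([C@@H](C)CCCO)[C@@H](OC(=O)CC(C)C)[C@H]12 | target

**Step count and risks**

Total step count: 10. Longest linear sequence: 10 steps (1 to 18); 3 and 16 enter in steps 2 and 9.

Steps most likely to fail:

Step 5 (the step labelled as a proposed new method). Salt formation between the substrate acid and the tertiary amine of the catalyst may shut down the proton shuttle, or an uncatalysed isomerisation and lactonisation may erode the enantiomeric purity at C3a. The fallback separates the two events and sets out from 7. The acid is esterified with allyl alcohol (dicyclohexylcarbodiimide, catalytic 4-dimethylaminopyridine, CH2Cl2, 0 °C) to give prop-2-en-1-yl 2-{4-oxo-5-[(2S)-5-(TBSO)pentan-2-yl]cyclohex-1-en-1-yl}acetate F1. This neutral cyclohex-3-enone is isomerised with the same chiral diamine and a carboxylic acid co-catalyst, the reaction type already established for such substrates, to give prop-2-en-1-yl 2-{(1R)-4-oxo-5-[(2S)-5-(TBSO)pentan-2-yl]cyclohex-2-en-1-yl}acetate F2. The allyl group is then removed with Pd(PPh3)4 and morpholine in THF; the liberated acid 8 closes under the amine, and the route is rejoined at 9.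

Step 6. Enolisation may go toward C7 instead of C5, β-hydride elimination may run into the side chain (which would also erase C2′), or over-oxidation may be followed by loss of the lactone carboxylate and aromatisation. The fallback avoids any enolisation of the ketone and sets out from 9. MeLi/CeCl3 (THF, −78 °C) adds the methyl group to give (3aR,7aR)-6-hydroxy-6-methyl-5-[(2S)-5-(TBSO)pentan-2-yl]hexahydro-1-benzofuran-2(3H)-one F3. Dehydration with the Burgess reagent toward the only tertiary β-hydrogen gives the tetrasubstituted alkene (3aR,7aR)-6-methyl-5-[(2S)-5-(TBSO)pentan-2-yl]-3a,4,7,7a-tetrahydro-1-benzofuran-2(3H)-one F4. A singlet-oxygen ene reaction (O2, light, tetraphenylporphyrin, CH2Cl2, 0 °C) should then abstract a C4 hydrogen, because the C7 hydrogens are deactivated by the C7a–O bond and the C2′–H lies in the alkene plane. This gives (3aS,7aR)-6-hydroperoxy-6-methyl-5-[(2S)-5-(TBSO)pentan-2-yl]-3a,6,7,7a-tetrahydro-1-benzofuran-2(3H)-one F5, which PPh3 reduces to 12, where the route is rejoined.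

Step 9. The allyl cation may lose a proton (diene formation and then aromatisation), may be captured on the concave face or at C6, or the silyl ether may be cleaved prematurely. The fallback replaces ionisation by oxidation, reduction and inversion, and sets out from 15. Oxidative 1,3-transposition with pyridinium chlorochromate (C5H5NH)[CrO3Cl] and NaOAc in CH2Cl2 gives (3aR,7aR)-6-methyl-3-methylidene-5-[(2S)-5-(TBSO)pentan-2-yl]-3,3a,7,7a-tetrahydro-1-benzofuran-2,4-dione F6. Reduction with NaBH4 and CeCl3·7H2O (MeOH, −78 °C) should deliver hydride on the convex face and give (3aS,4R,7aR)-4-hydroxy-6-methyl-3-methylidene-5-[(2S)-5-(TBSO)pentan-2-yl]-3a,4,7,7a-tetrahydro-1-benzofuran-2(3H)-one F7. This alcohol is used at once, because its hydroxyl is cis to C3 and could attack the lactone carbonyl. Mitsunobu esterification with 16 (PPh3, diisopropyl azodicarboxylate, toluene, 0 °C to rt) inverts C4 and rejoins the route at 17.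

Further compounds
F1 | step 5 | prop-2-en-1-yl 2-{4-oxo-5-[(2S)-5-(tert-butyldimethylsilyloxy)pentan-2-yl]cyclohex-1-en-1-yl}acetate (C5 epimers) | C=CCOC(=O)CC1=CCC(=O)C([C@@H](C)CCCO[Si](C)(C)C(C)(C)C)C1
F2 | step 5 | prop-2-en-1-yl 2-{(1R)-4-oxo-5-[(2S)-5-(tert-butyldimethylsilyloxy)pentan-2-yl]cyclohex-2-en-1-yl}acetate (C5 epimers) | C1[C@H](CC(=O)OCC=C)C=CC(=O)C1[C@@H](C)CCCO[Si](C)(C)C(C)(C)C
F3 | step 6 | (3aR,7aR)-6-hydroxy-6-methyl-5-[(2S)-5-(tert-butyldimethylsilyloxy)pentan-2-yl]hexahydro-1-benzofuran-2(3H)-one (C5 and C6 epimers) | C1C(=O)O[C@@H]2CC(C)(O)C([C@@H](C)CCCO[Si](C)(C)C(C)(C)C)C[C@H]12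
F4 | step 6 | (3aR,7aR)-6-methyl-5-[(2S)-5-(tert-butyldimethylsilyloxy)pentan-2-yl]-3a,4,7,7a-tetrahydro-1-benzofuran-2(3H)-one | C1C(=O)O[C@@H]2CC(C)=C([C@@H](C)CCCO[Si](C)(C)C(C)(C)C)C[C@H]12
F5 | step 6 | (3aS,7aR)-6-hydroperoxy-6-methyl-5-[(2S)-5-(tert-butyldimethylsilyloxy)pentan-2-yl]-3a,6,7,7a-tetrahydro-1-benzofuran-2(3H)-one (C6 epimers) | C1C(=O)O[C@@H]2CC(C)(OO)C([C@@H](C)CCCO[Si](C)(C)C(C)(C)C)=C[C@H]12
F6 | step 9 | (3aR,7aR)-6-methyl-3-methylidene-5-[(2S)-5-(tert-butyldimethylsilyloxy)pentan-2-yl]-3,3a,7,7a-tetrahydro-1-benzofuran-2,4-dione | C=C1C(=O)O[C@@H]2CC(C)=C([C@@H](C)CCCO[Si](C)(C)C(C)(C)C)C(=O)[C@H]12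
F7 | step 9 | (3aS,4R,7aR)-4-hydroxy-6-methyl-3-methylidene-5-[(2S)-5-(tert-butyldimethylsilyloxy)pentan-2-yl]-3a,4,7,7a-tetrahydro-1-benzofuran-2(3H)-one | C=C1C(=O)O[C@@H]2CC(C)=C([C@@H](C)CCCO[Si](C)(C)C(C)(C)C)[C@H](O)[C@H]12
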